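The upper flavan unit's pyran (C) ring is closed by stitching its phloroglucinol A ring onto a preformed O1–C2–C3–C4 chain. 3,5-Bis(benzyloxy)benzyne is captured by the C2 alkoxide (O1–C8a), and the aryl anion so formed opens the neighbouring trans-C3/C4 epoxide at benzylic C4 (C4a–C4) with inversion. This exploits the 1,3-relationship of O1 and C4 and the trans C3–O/C4–aryl array, and frees O3 for in-flask galloylation. The precursor is a threo trans-epoxy alcohol attached to C6 of an 8-bromo epicatechin-gallate-(4β→8)-catechin dimer by Suzuki coupling and Shi epoxidation.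

Key step: step 14

Remark: the target is read as a trimer (both upper units 2R,3R with 2,3-cis-3,4-trans; lower unit 2R,3S). Compounds 6, 11, 17 and the L-series (ent) Shi ketone are taken as purchasable.

**Step 1**
Reactants: 1 (−)-epicatechin
Product: 2 5,7,3′,4′-tetra-O-benzyl-(−)-epicatechin
Conditions: BnBr, K2CO3, DMF, 0 °C → rt
Reagents that add atoms: benzyl bromide BrCc1ccccc1
Why: Williamson etherification of the four phenols, which are far more acidic than the C3 carbinol, leaves 3-OH free and touches no stereocentre.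

**Step 2**
Reactants: 2 5,7,3′,4′-tetra-O-benzyl-(−)-epicatechin
Product: 3 5,7,3′,4′-tetra-O-benzyl-4β-(2-ethoxyethoxy)epicatechin (2,3-cis-3,4-trans)
Conditions: DDQ, 2-ethoxyethanol, CH2Cl2, rt
Reagents that add atoms: 2-ethoxyethanol CCOCCO
Why: Oxidative benzylic etherification, in which DDQ abstracts hydride from the A-ring-activated C4 and the alcohol captures the cation anti to the axial C3–OH, sets the 3,4-trans (4β) ether.

**Step 3**
Reactants: 3 5,7,3′,4′-tetra-O-benzyl-4β-(2-ethoxyethoxy)epicatechin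
Product: 5 8-bromo-6-iodo-5,7,3′,4′-tetra-O-benzyl-4β-(2-ethoxyethoxy)epicatechin, via 8-bromo ether 4 (not isolated)
Conditions: NBS, NaHCO3, CH2Cl2, −78 → 0 °C; then NIS, MeCN, rt, dark
Reagents that add atoms: N-bromosuccinimide O=C1CCC(=O)N1Br; N-iodosuccinimide O=C1CCC(=O)N1I
Why: Electrophilic aromatic halogenation of the most electron-rich ring, in which NBS takes the less hindered C8 and NIS then fills C6, the only A-ring position left, so that iodine marks C6 for C–C coupling and bromine blocks C8.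

**Step 4**
Reactants: 5 8-bromo-6-iodo ether; 6 3,4,5-tris(benzyloxy)benzoyl chloride
Product: 7 3-O-[3,4,5-tris(benzyloxy)benzoyl] ester of 5 (C4 donor)
Conditions: DMAP, pyridine, CH2Cl2, rt
Reagents that add atoms: none
Why: DMAP-catalysed acylation of the only free hydroxyl installs the middle-unit gallate, which also masks O3 for all later steps.

**Step 5**
Reactants: 8 (+)-catechin
Product: 9 3,5,7,3′,4′-penta-O-benzyl-(+)-catechin
Conditions: NaH, BnBr, DMF, −20 °C → rt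
Reagents that add atoms: benzyl bromide BrCc1ccccc1
Why: Exhaustive Williamson benzylation caps all five hydroxyls, so that the lower O3 carries a group that leaves only in the final hydrogenolysis.

**Step 6**
Reactants: 7 C4 donor; 9 penta-O-benzylcatechin
Product: 10 protected dimer iodide, i.e. 8-bromo-6-iodo-epicatechin 3-O-gallate-(4β→8)-catechin with all other oxygens benzylated
Conditions: TMSOTf (cat.), CH2Cl2, −78 → −40 °C; Et3N quench
Reagents that add atoms: none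
Why: Lewis-acid ionisation of the C4 ether gives a benzylic cation, shielded on one face by the participating 3-O-acyl group, that is attacked by the more accessible C8 of 9 in a Friedel–Crafts flavan coupling trans to O3 (4β→8), while the donor cannot self-condense because its C6 and C8 carry halogens.

**Step 7**
Reactants: 11 3,4-bis(benzyloxy)benzaldehyde
Product: 12 rac-1-[3,4-bis(benzyloxy)phenyl]prop-2-yn-1-ol
Conditions: ethynylmagnesium bromide, THF, 0 °C
Reagents that add atoms: ethynylmagnesium bromide C#C[Mg]Br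
Why: Grignard addition to the aldehyde gives the racemic propargylic alcohol.

**Step 8**
Reactants: 12 rac-1-[3,4-bis(benzyloxy)phenyl]prop-2-yn-1-ol
Product: 13 (S)-1-[3,4-bis(benzyloxy)phenyl]prop-2-yn-1-ol
Conditions: Novozym 435, vinyl acetate, MTBE, 35 °C, to about half conversion
Reagents that add atoms: none
Why: Lipase kinetic resolution (Kazlauskas rule, aryl as large and ethynyl as medium group) should acetylate the R alcohol and leave the S alcohol, whose carbinol becomes C2 of the upper unit.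

**Step 9**
Reactants: 13 (S)-propargylic alcohol
Product: 14 (S,E)-1-[3,4-bis(benzyloxy)phenyl]-3-(4,4,5,5-tetramethyl-1,3,2-dioxaborolan-2-yl)prop-2-en-1-ol
Conditions: B2pin2, CuCl (cat.), Xantphos (cat.), NaOtBu (cat.), MeOH, THF, rt
Reagents that add atoms: bis(pinacolato)diboron CC1(C)OB(OC1(C)C)B1OC(C)(C)C(C)(C)O1
Why: Copper-catalysed anti-Markovnikov protoboration (syn addition of Cu–Bpin, then protonolysis by MeOH) gives the E-alkenyl boronate without touching the carbinol.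

**Step 10**
Reactants: 10 protected dimer iodide; 14 alkenyl boronate
Product: 15 dimer carrying at C6 of its upper unit the (S,E)-3-[3,4-bis(benzyloxy)phenyl]-3-hydroxyprop-1-enyl group
Conditions: PdCl2(dppf) (cat.), K3PO4, THF/H2O, 50 °C
Reagents that add atoms: none
Why: Suzuki–Miyaura coupling at the C–I bond, which undergoes oxidative addition far faster than the equally hindered C8–Br bond, transfers the alkenyl group with retention of E geometry.

**Step 11**
Reactants: 15 allylic alcohol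
Product: 16 threo trans-epoxy alcohol, (R)-carbinol with (2S,3S)-oxirane whose C3 carries the dimer aryl group
Conditions: ent-Shi ketone (0.3 equiv), 30% H2O2, aq K2CO3/EDTA, MeCN–EtOH–CH2Cl2, 0 °C; used crude
Reagents that add atoms: hydrogen peroxide OO
Why: Shi asymmetric epoxidation, in which the dioxirane of the L-series ketone attacks the E-alkene through the spiro transition state in the sense opposite to the (R,R)-epoxides given by the D-fructose ketone, sets the (S,S)-trans-epoxide under catalyst control and hence threo to the carbinol.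

**Step 12**
Reactants: 17 3,5-bis(benzyloxy)phenol
Product: 18 2-bromo-3,5-bis(benzyloxy)phenol
Conditions: NBS, i-Pr2NH (cat.), CH2Cl2, −78 → 0 °C
Reagents that add atoms: N-bromosuccinimide O=C1CCC(=O)N1Br
Why: Amine-catalysed ortho-selective bromination of the phenol (N-bromoamine delivered by hydrogen bonding to OH) places bromine between OH and OBn.

**Step 13**
Reactants: 18 2-bromo-3,5-bis(benzyloxy)phenol
Product: 21 3,5-bis(benzyloxy)-2-(trimethylsilyl)phenyl triflate, via O-trimethylsilyl ether 19 (not isolated), via lithium 2-silylphenolate 20 (not isolated)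
Conditions: HMDS, THF, reflux, evaporate; n-BuLi, THF, −78 °C; Tf2O, −78 °C → rt
Reagents that add atoms: hexamethyldisilazane C[Si](C)(C)N[Si](C)(C)C; triflic anhydride O=S(=O)(OS(=O)(=O)C(F)(F)F)C(F)(F)F
Why: O-silylation, Br/Li exchange and retro-Brook 1,3-O→C silyl shift give the ortho-silyl phenolate, which is triflated to the Kobayashi-type aryne precursor.

**Step 14**
Reactants: 16 threo trans-epoxy alcohol; 21 aryne precursor; 6 3,4,5-tris(benzyloxy)benzoyl chloride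
Product: 25 fully protected trimer (8-bromo on the middle unit, nineteen benzyl ethers, both gallates in place), via potassium alkoxide of the epoxy alcohol 22 (not isolated), via 3,5-bis(benzyloxy)benzyne 23 (not isolated), via potassium 3-olate of the annulated flavan 24 (not isolated)
Conditions: KH (1.0 equiv), 18-crown-6, THF, −40 °C; 21 (slow addition), KF, −20 °C → rt; then 6, DMAP, 0 °C → rt
Reagents that add atoms: none
Why: Proposed new method: fluoride-induced 1,2-elimination of 21 gives aryne 23; alkoxide 22 adds to the aryne carbon remote from the flanking benzyloxy group (O1–C8a, the usual meta selectivity of 3-alkoxyarynes), and the aryl anion so placed at C4a opens the adjacent epoxide at C4 (C4a–C4) to give 3-olate 24, which 6 acylates in the same flask. The closest known reactions are aryne annulations in which an O-nucleophile adds and the aryl anion is trapped by a tethered electrophile (xanthone, xanthene and chroman syntheses) and Parham-type aryl-anion/epoxide cyclisations; an epoxide as the internal trap of an aryne adduct is the new element. The pyran ring closes in the 6-endo-tet mode at the epoxide, preferred over 5-exo attack at C3 because C4 is benzylic to the 2,4,6-trioxygenated ring of the middle unit. C2 and C3 keep their C–O bonds and hence their configuration, whereas C4 is inverted by backside attack, so the trans-epoxide delivers the 2,3-cis-3,4-trans array. The step needs the C2 alkoxide as the only nucleophile (all other hydroxyls are benzylated or acylated), an aprotic medium so that the aryl anion is not quenched (KH leaves only H2), and a scarce aryne (slow addition, low temperature) so that neither Payne migration of 22 nor O-arylation of 24 competes.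

**Step 15**
Reactants: 25 fully protected trimer
Product: 26 CNP0112921.1 (target)
Conditions: H2, Pd(OH)2/C, Et3N, THF/MeOH/H2O, rt
Reagents that add atoms: none
Why: Hydrogenolysis over Pearlman's catalyst removes the nineteen benzyl ethers and, with Et3N as HBr scavenger, the C8 bromide, while the aryl esters, the interflavan bonds and all stereocentres are untouched.

**Compound list**

1 | (−)-epicatechin | O[C@@H]1Cc2c(O)cc(O)cc2O[C@@H]1c1ccc(O)c(O)c1 | starting material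
2 | 5,7,3′,4′-tetra-O-benzyl-(−)-epicatechin | O[C@@H]1Cc2c(OCc3ccccc3)cc(OCc3ccccc3)cc2O[C@@H]1c1ccc(OCc2ccccc2)c(OCc2ccccc2)c1 | intermediate
3 | 5,7,3′,4′-tetra-O-benzyl-4β-(2-ethoxyethoxy)epicatechin | O[C@@H]1[C@@H](OCCOCC)c2c(OCc3ccccc3)cc(OCc3ccccc3)cc2O[C@@H]1c1ccc(OCc2ccccc2)c(OCc2ccccc2)c1 | intermediate
4 | 8-bromo derivative of 3 | O[C@@H]1[C@@H](OCCOCC)c2c(OCc3ccccc3)cc(OCc3ccccc3)c(Br)c2O[C@@H]1c1ccc(OCc2ccccc2)c(OCc2ccccc2)c1 | intermediate
5 | 8-bromo-6-iodo derivative of 3 | O[C@@H]1[C@@H](OCCOCC)c2c(OCc3ccccc3)c(I)c(OCc3ccccc3)c(Br)c2O[C@@H]1c1ccc(OCc2ccccc2)c(OCc2ccccc2)c1 | intermediate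
6 | 3,4,5-tris(benzyloxy)benzoyl chloride | O=C(Cl)c1cc(OCc2ccccc2)c(OCc2ccccc2)c(OCc2ccccc2)c1 | starting material
7 | 3-O-[3,4,5-tris(benzyloxy)benzoyl] ester of 5 (C4 donor) | O=C(O[C@@H]1[C@@H](OCCOCC)c2c(OCc3ccccc3)c(I)c(OCc3ccccc3)c(Br)c2O[C@@H]1c1ccc(OCc2ccccc2)c(OCc2ccccc2)c1)c1cc(OCc2ccccc2)c(OCc2ccccc2)c(OCc2ccccc2)c1 | intermediate
8 | (+)-catechin | O[C@H]1Cc2c(O)cc(O)cc2O[C@@H]1c1ccc(O)c(O)c1 | starting material
9 | 3,5,7,3′,4′-penta-O-benzyl-(+)-catechin | c1ccccc1CO[C@H]1Cc2c(OCc3ccccc3)cc(OCc3ccccc3)cc2O[C@@H]1c1ccc(OCc2ccccc2)c(OCc2ccccc2)c1 | intermediate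
10 | protected dimer iodide (upper unit 8-bromo-6-iodo, 3-O-tribenzylgalloyl; 4β→8 to penta-O-benzylcatechin) | Ic5c(OCc9ccccc9)c(Br)c6c(c5OCc9ccccc9)[C@H](c3c(OCc9ccccc9)cc(OCc9ccccc9)c4c3O[C@H](c7ccc(OCc9ccccc9)c(OCc9ccccc9)c7)[C@@H](OCc9ccccc9)C4)[C@@H](OC(=O)c8cc(OCc9ccccc9)c(OCc9ccccc9)c(OCc9ccccc9)c8)[C@@H](c7ccc(OCc9ccccc9)c(OCc9ccccc9)c7)O6 | intermediate
11 | 3,4-bis(benzyloxy)benzaldehyde | O=Cc1ccc(OCc2ccccc2)c(OCc2ccccc2)c1 | starting material
12 | rac-1-[3,4-bis(benzyloxy)phenyl]prop-2-yn-1-ol | OC(C#C)c1ccc(OCc2ccccc2)c(OCc2ccccc2)c1 | intermediate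
13 | (S)-1-[3,4-bis(benzyloxy)phenyl]prop-2-yn-1-ol | O[C@@H](C#C)c1ccc(OCc2ccccc2)c(OCc2ccccc2)c1 | intermediate
14 | (S,E)-1-[3,4-bis(benzyloxy)phenyl]-3-(pinacolboryl)prop-2-en-1-ol | O[C@@H](/C=C/B1OC(C)(C)C(C)(C)O1)c1ccc(OCc2ccccc2)c(OCc2ccccc2)c1 | intermediate
15 | dimer with (S,E)-3-aryl-3-hydroxyprop-1-enyl group at C6 of the upper unit | O[C@@H](/C=C/c5c(OCc9ccccc9)c(Br)c6c(c5OCc9ccccc9)[C@H](c3c(OCc9ccccc9)cc(OCc9ccccc9)c4c3O[C@H](c7ccc(OCc9ccccc9)c(OCc9ccccc9)c7)[C@@H](OCc9ccccc9)C4)[C@@H](OC(=O)c8cc(OCc9ccccc9)c(OCc9ccccc9)c(OCc9ccccc9)c8)[C@@H](c7ccc(OCc9ccccc9)c(OCc9ccccc9)c7)O6)c7ccc(OCc9ccccc9)c(OCc9ccccc9)c7 | intermediate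
16 | threo trans-epoxy alcohol ((R)-carbinol, (2S,3S)-oxirane) | O[C@@H]([C@@H]1O[C@H]1c5c(OCc9ccccc9)c(Br)c6c(c5OCc9ccccc9)[C@H](c3c(OCc9ccccc9)cc(OCc9ccccc9)c4c3O[C@H](c7ccc(OCc9ccccc9)c(OCc9ccccc9)c7)[C@@H](OCc9ccccc9)C4)[C@@H](OC(=O)c8cc(OCc9ccccc9)c(OCc9ccccc9)c(OCc9ccccc9)c8)[C@@H](c7ccc(OCc9ccccc9)c(OCc9ccccc9)c7)O6)c7ccc(OCc9ccccc9)c(OCc9ccccc9)c7 | intermediate
17 | 3,5-bis(benzyloxy)phenol | Oc1cc(OCc2ccccc2)cc(OCc2ccccc2)c1 | starting material
18 | 2-bromo-3,5-bis(benzyloxy)phenol | Oc1cc(OCc2ccccc2)cc(OCc2ccccc2)c1Br | intermediate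
19 | O-trimethylsilyl ether of 18 | C[Si](C)(C)Oc1cc(OCc2ccccc2)cc(OCc2ccccc2)c1Br | intermediate
20 | lithium 3,5-bis(benzyloxy)-2-(trimethylsilyl)phenolate | [Li+].[O-]c1cc(OCc2ccccc2)cc(OCc2ccccc2)c1[Si](C)(C)C | intermediate
21 | 3,5-bis(benzyloxy)-2-(trimethylsilyl)phenyl trifluoromethanesulfonate | C[Si](C)(C)c1c(OCc2ccccc2)cc(OCc2ccccc2)cc1OS(=O)(=O)C(F)(F)F | intermediate
22 | potassium alkoxide of 16 | [K+].[O-][C@@H]([C@@H]1O[C@H]1c5c(OCc9ccccc9)c(Br)c6c(c5OCc9ccccc9)[C@H](c3c(OCc9ccccc9)cc(OCc9ccccc9)c4c3O[C@H](c7ccc(OCc9ccccc9)c(OCc9ccccc9)c7)[C@@H](OCc9ccccc9)C4)[C@@H](OC(=O)c8cc(OCc9ccccc9)c(OCc9ccccc9)c(OCc9ccccc9)c8)[C@@H](c7ccc(OCc9ccccc9)c(OCc9ccccc9)c7)O6)c7ccc(OCc9ccccc9)c(OCc9ccccc9)c7 | intermediate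
23 | 3,5-bis(benzyloxy)benzyne | C1#CC(OCc2ccccc2)=CC(OCc2ccccc2)=C1 | intermediate
24 | potassium 3-olate of the annulated upper flavan (2,3-cis-3,4-trans) | [K+].[O-][C@@H]1[C@@H](c5c(OCc9ccccc9)c(Br)c6c(c5OCc9ccccc9)[C@H](c3c(OCc9ccccc9)cc(OCc9ccccc9)c4c3O[C@H](c7ccc(OCc9ccccc9)c(OCc9ccccc9)c7)[C@@H](OCc9ccccc9)C4)[C@@H](OC(=O)c8cc(OCc9ccccc9)c(OCc9ccccc9)c(OCc9ccccc9)c8)[C@@H](c7ccc(OCc9ccccc9)c(OCc9ccccc9)c7)O6)c2c(OCc9ccccc9)cc(OCc9ccccc9)cc2O[C@@H]1c7ccc(OCc9ccccc9)c(OCc9ccccc9)c7 | intermediate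
25 | fully protected trimer (nonadeca-O-benzyl, 8-bromo on the middle unit) | O=C(O[C@@H]1[C@@H](c5c(OCc9ccccc9)c(Br)c6c(c5OCc9ccccc9)[C@H](c3c(OCc9ccccc9)cc(OCc9ccccc9)c4c3O[C@H](c7ccc(OCc9ccccc9)c(OCc9ccccc9)c7)[C@@H](OCc9ccccc9)C4)[C@@H](OC(=O)c8cc(OCc9ccccc9)c(OCc9ccccc9)c(OCc9ccccc9)c8)[C@@H](c7ccc(OCc9ccccc9)c(OCc9ccccc9)c7)O6)c2c(OCc9ccccc9)cc(OCc9ccccc9)cc2O[C@@H]1c7ccc(OCc9ccccc9)c(OCc9ccccc9)c7)c8cc(OCc9ccccc9)c(OCc9ccccc9)c(OCc9ccccc9)c8 | intermediate
26 | CNP0112921.1 | O=C(O[C@@H]1[C@@H](c2c(O)cc3c(c2O)[C@H](c2c(O)cc(O)c4c2O[C@H](c2ccc(O)c(O)c2)[C@@H](O)C4)[C@@H](OC(=O)c2cc(O)c(O)c(O)c2)[C@@H](c2ccc(O)c(O)c2)O3)c2c(O)cc(O)cc2O[C@@H]1c1ccc(O)c(O)c1)c1cc(O)c(O)c(O)c1 | target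

**Totals**

Total steps: 15. Longest linear sequence: 9 steps (1, 2, 3, 4, 6, 10, 11, 14, 15).

**Steps most likely to fail**

Step 14 (Proposed new method). The alkoxide may undergo Payne migration before the aryne appears. The aryl anion may be protonated or may attack C3 (5-exo) instead of C4. The product alkoxide may be O-arylated by excess aryne. The fallback sets out from 16 and separates the two bond formations with known chemistry. 16 would be O-arylated by plain aryne O–H insertion without base (21, CsF, MeCN/THF, rt) to give the 3,5-bis(benzyloxy)phenyl ether of the epoxy alcohol F1. A catalytic Lewis acid (BF3·OEt2, CH2Cl2, −78 °C) would then trigger the intramolecular Friedel–Crafts epoxide–arene cyclisation, 6-endo at the benzylic carbon and anti to the C3 oxygen, to the free upper-unit 3-ol F2. Acylation of F2 with 6 and DMAP in pyridine rejoins the route at 25.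

Step 11. Facial control may be poor on a large, lipophilic substrate that already bears a carbinol. The very electron-rich styrene oxide may open or rearrange during reaction or isolation. The fallback sets out from 15 and replaces electrophilic by nucleophilic epoxidation. MnO2 oxidation of the allylic alcohol would give the E-chalcone F3. Juliá–Colonna epoxidation (poly-L-leucine, urea–H2O2, DBU, THF) would give the (αR,βS)-trans-epoxy ketone F4. CBS reduction ((R)-Me-CBS, catecholborane, −78 °C, aryl as the large group) would set the carbinol under reagent control and rejoin the route at 16.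

Step 10. Oxidative addition and transmetalation at the doubly ortho-substituted iodide may be slow, so that protodeiodination or reaction at the C8–Br bond intrudes. The acid-sensitive diaryl allylic alcohol may ionise on work-up. The fallback sets out from 10 and 13 and uses a sterically less demanding alkyne partner. Sonogashira coupling (PdCl2(PPh3)2, CuI, Et3N/THF) would give the propargylic alcohol F5. Ruthenium-catalysed trans-hydrosilylation ([Cp*Ru(MeCN)3]PF6, (EtO)3SiH, CH2Cl2) would give the vinylsilane F6, with silicon on the alkene carbon that carries the dimer aryl group. Protodesilylation (TBAF, CuI, THF) would deliver the E-alkene and rejoin the route at 15.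

**Further compounds**

F1 | step 14 | 3,5-bis(benzyloxy)phenyl ether of epoxy alcohol 16 | c1c(OCc9ccccc9)cc(OCc9ccccc9)cc1O[C@@H]([C@@H]2O[C@H]2c5c(OCc9ccccc9)c(Br)c6c(c5OCc9ccccc9)[C@H](c3c(OCc9ccccc9)cc(OCc9ccccc9)c4c3O[C@H](c7ccc(OCc9ccccc9)c(OCc9ccccc9)c7)[C@@H](OCc9ccccc9)C4)[C@@H](OC(=O)c8cc(OCc9ccccc9)c(OCc9ccccc9)c(OCc9ccccc9)c8)[C@@H](c7ccc(OCc9ccccc9)c(OCc9ccccc9)c7)O6)c7ccc(OCc9ccccc9)c(OCc9ccccc9)c7
F2 | step 14 | protected trimer with free 3-OH on the upper unit (neutral form of 24) | O[C@@H]1[C@@H](c5c(OCc9ccccc9)c(Br)c6c(c5OCc9ccccc9)[C@H](c3c(OCc9ccccc9)cc(OCc9ccccc9)c4c3O[C@H](c7ccc(OCc9ccccc9)c(OCc9ccccc9)c7)[C@@H](OCc9ccccc9)C4)[C@@H](OC(=O)c8cc(OCc9ccccc9)c(OCc9ccccc9)c(OCc9ccccc9)c8)[C@@H](c7ccc(OCc9ccccc9)c(OCc9ccccc9)c7)O6)c2c(OCc9ccccc9)cc(OCc9ccccc9)cc2O[C@@H]1c7ccc(OCc9ccccc9)c(OCc9ccccc9)c7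
F3 | step 11 | E-chalcone (enone from oxidation of 15) | O=C(/C=C/c5c(OCc9ccccc9)c(Br)c6c(c5OCc9ccccc9)[C@H](c3c(OCc9ccccc9)cc(OCc9ccccc9)c4c3O[C@H](c7ccc(OCc9ccccc9)c(OCc9ccccc9)c7)[C@@H](OCc9ccccc9)C4)[C@@H](OC(=O)c8cc(OCc9ccccc9)c(OCc9ccccc9)c(OCc9ccccc9)c8)[C@@H](c7ccc(OCc9ccccc9)c(OCc9ccccc9)c7)O6)c7ccc(OCc9ccccc9)c(OCc9ccccc9)c7
F4 | step 11 | (αR,βS)-trans-epoxy ketone | O=C([C@@H]1O[C@H]1c5c(OCc9ccccc9)c(Br)c6c(c5OCc9ccccc9)[C@H](c3c(OCc9ccccc9)cc(OCc9ccccc9)c4c3O[C@H](c7ccc(OCc9ccccc9)c(OCc9ccccc9)c7)[C@@H](OCc9ccccc9)C4)[C@@H](OC(=O)c8cc(OCc9ccccc9)c(OCc9ccccc9)c(OCc9ccccc9)c8)[C@@H](c7ccc(OCc9ccccc9)c(OCc9ccccc9)c7)O6)c7ccc(OCc9ccccc9)c(OCc9ccccc9)c7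
F5 | step 10 | propargylic alcohol from Sonogashira coupling of 10 with 13 (carbinol configuration of 13) | O[C@@H](C#Cc5c(OCc9ccccc9)c(Br)c6c(c5OCc9ccccc9)[C@H](c3c(OCc9ccccc9)cc(OCc9ccccc9)c4c3O[C@H](c7ccc(OCc9ccccc9)c(OCc9ccccc9)c7)[C@@H](OCc9ccccc9)C4)[C@@H](OC(=O)c8cc(OCc9ccccc9)c(OCc9ccccc9)c(OCc9ccccc9)c8)[C@@H](c7ccc(OCc9ccccc9)c(OCc9ccccc9)c7)O6)c7ccc(OCc9ccccc9)c(OCc9ccccc9)c7
F6 | step 10 | triethoxysilyl vinylsilane from trans-hydrosilylation of F5 (Si on the aryl-bearing carbon, cis to the carbinol carbon) | O[C@@H](/C=C(/c5c(OCc9ccccc9)c(Br)c6c(c5OCc9ccccc9)[C@H](c3c(OCc9ccccc9)cc(OCc9ccccc9)c4c3O[C@H](c7ccc(OCc9ccccc9)c(OCc9ccccc9)c7)[C@@H](OCc9ccccc9)C4)[C@@H](OC(=O)c8cc(OCc9ccccc9)c(OCc9ccccc9)c(OCc9ccccc9)c8)[C@@H](c7ccc(OCc9ccccc9)c(OCc9ccccc9)c7)O6)[Si](OCC)(OCC)OCC)c7ccc(OCc9ccccc9)c(OCc9ccccc9)c7
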